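The C40 chain is cut at C15=C15' into two C20 halves (sulfone plus aldehyde), and each half at C9–CH3 and C10–C11. Everything rests on one operation: zirconium-catalysed syn methylalumination of a ring-bound buta-1,3-diyne and palladium-catalysed coupling of the resulting alkenylalane with an (E,E)-iododiene, which delivers the 9E enyne and the whole C7–C15 chain in one flask. The step exploits the free C9≡C10–H end of the diyne on ring A, the only alkyne open to attack because C7≡C8 is shielded by tetrasubstituted C6 and the C1 gem-dimethyl and C5 methyl groups. Its precursor is the C3-silylated ring A carrying the butadiynyl group at C6. Both rings derive from one silylated (S)-phorenol and one monosilylated butadiyne.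

Key step: step 9

Assumption: carotenoid numbering is used (unprimed for the monohydroxy ring A half, primed for the dihydroxy ring B half); TBS = tert-butyldimethylsilyl, TMS = trimethylsilyl, BT = 1,3-benzothiazol-2-yl, DIAD = diisopropyl azodicarboxylate; the C6' epimers of 22 are carried on together because step 14 removes that centre; all polyenes are handled under argon in dim light.

Step 1
Reactants: 1 ketoisophorone
Product: 2 (S)-phorenol [(4S)-4-hydroxy-2,6,6-trimethylcyclohex-2-en-1-one]
Conditions: Ru[(S,S)-TsNCH(Ph)CH(Ph)NH](p-cymene) (1 mol%), i-PrOH, rt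
Reagents that add atoms: none
Why: Noyori-type asymmetric transfer hydrogenation should reduce only the unhindered C4 carbonyl (the C1 carbonyl is flanked by the quaternary carbon and the methyl-bearing alkene carbon), and the chiral ruthenium hydride sets the carbinol centre, the (S,S) ligand being expected to give 4S when the enone π system takes the place of the aryl group of an aryl alkyl ketone; this centre becomes C3 of ring A and C3' of ring B.

Step 2
Reactants: 2 (S)-phorenol
Product: 3 (S)-phorenol TBS ether [(4S)-4-(TBSO)-2,6,6-trimethylcyclohex-2-en-1-one]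
Conditions: TBSCl, imidazole, DMF, rt
Reagents that add atoms: tert-butyldimethylsilyl chloride, CC(C)(C)[Si](C)(C)Cl
Why: Imidazole-promoted O-silylation of a secondary alcohol, which leaves the enone and the stereocentre untouched.

Step 3
Reactants: 3 (S)-phorenol TBS ether
Product: 5 ring A enol triflate [(4R)-4-(TBSO)-2,6,6-trimethylcyclohex-1-en-1-yl trifluoromethanesulfonate], via lithium enolate 4 (not isolated)
Conditions: LiBH(s-Bu)3 (1.1 equiv), THF, −78 °C; then PhNTf2, −78 °C → rt; aq. NH4Cl
Reagents that add atoms: N-phenylbis(trifluoromethanesulfonimide), O=S(=O)(N(c1ccccc1)S(=O)(=O)C(F)(F)F)C(F)(F)F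
Why: Conjugate reduction with in-situ enolate O-triflation: the bulky borohydride is kept from the shielded carbonyl and adds hydride to the unsubstituted β-carbon, and the single tetrasubstituted enolate 4 is sulfonylated on oxygen, the silyloxy group being γ to the carbonyl carbon and so unable to eliminate, while the carbinol centre is untouched (S becomes R only through a change in CIP ranking).

Step 4
Reactants: 6 1,4-bis(trimethylsilyl)buta-1,3-diyne
Product: 8 trimethylsilylbutadiyne [buta-1,3-diyn-1-yl(trimethyl)silane], via lithium diynide 7 (not isolated)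
Conditions: MeLi·LiBr (1.0 equiv), Et2O, rt; aq. NH4Cl, 0 °C; dried and concentrated cold to a stock solution (Et2O/THF), stored at −20 °C
Reagents that add atoms: none
Why: Mono-protiodesilylation: methyllithium attacks one silicon of the symmetrical diyne and expels the lithium diynide 7, whose negative charge protects the second C–Si bond, and protonation on work-up gives the terminal diyne, which is kept in cold solution because it is volatile and oligomerises when neat.

Step 5
Reactants: 5 ring A enol triflate; 8 trimethylsilylbutadiyne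
Product: 9 ring A silyl-capped diyne [tert-butyldimethyl({(1R)-3,5,5-trimethyl-4-[4-(trimethylsilyl)buta-1,3-diyn-1-yl]cyclohex-3-en-1-yl}oxy)silane]
Conditions: 8 (1.3 equiv), Pd(PPh3)4 (5 mol%), CuI (10 mol%), i-Pr2NH, degassed DMF, rt → 45 °C
Reagents that add atoms: none
Why: Sonogashira coupling: zerovalent palladium inserts into the C–O bond of the enol triflate, the alkynylcopper formed from 8, CuI and the amine hands over the diynyl group, and reductive elimination forms C6–C7; the silyl cap blocks the far alkyne terminus and rigorous degassing suppresses oxidative dimerisation of the diyne.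

Step 6
Reactants: 9 ring A silyl-capped diyne
Product: 10 ring A butadiyne [{[(1R)-4-(buta-1,3-diyn-1-yl)-3,5,5-trimethylcyclohex-3-en-1-yl]oxy}(tert-butyl)dimethylsilane]
Conditions: K2CO3 (cat.), MeOH/THF, 0 °C; aqueous work-up, pentane extract dried and exchanged into CH2Cl2, used at once
Reagents that add atoms: none
Why: Base-catalysed methanolysis of the alkynyl C–Si bond (protiodesilylation), to which the secondary silyl ether is inert; the terminal diyne is kept cold and dilute and is freed of methanol before it meets the alane.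

Step 7
Reactants: 11 (E)-3-methylpent-2-en-4-yn-1-ol
Product: 12 enynol TBS ether [tert-butyldimethyl{[(2E)-3-methylpent-2-en-4-yn-1-yl]oxy}silane]
Conditions: TBSCl, imidazole, CH2Cl2, 0 °C → rt
Reagents that add atoms: tert-butyldimethylsilyl chloride, CC(C)(C)[Si](C)(C)Cl
Why: Imidazole-promoted silylation of a primary allylic alcohol, which leaves the terminal alkyne and the E alkene untouched.

Step 8
Reactants: 12 enynol TBS ether
Product: 14 iododiene [tert-butyl{[(2E,4E)-5-iodo-3-methylpenta-2,4-dien-1-yl]oxy}dimethylsilane], via alkenylzirconocene chloride 13 (not isolated)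
Conditions: Cp2Zr(H)Cl, THF, rt, dark; then I2, 0 °C
Reagents that add atoms: iodine, II
Why: Hydrozirconation–iodination: Cp2Zr(H)Cl adds syn across the terminal alkyne with zirconium at the terminal carbon, and iodinolysis of the C–Zr bond proceeds with retention to give the 4E iodide, the 2E alkene being carried over from 11.

Step 9
Reactants: 10 ring A butadiyne; 15 trimethylaluminium; 14 iododiene
Product: 17 ring A C20 bis-silyl ether [tert-butyl({(2E,4E,6E)-9-[(4R)-4-(TBSO)-2,6,6-trimethylcyclohex-1-en-1-yl]-3,7-dimethylnona-2,4,6-trien-8-yn-1-yl}oxy)dimethylsilane], via ring A alkenylalane 16 (not isolated)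
Conditions: Me3Al (2 equiv), Cp2ZrCl2 (0.5 equiv), CH2Cl2, 0 °C → rt; then 14, ZnCl2 (1 equiv), Pd(PPh3)4 (5 mol%), THF, rt, dark
Reagents that add atoms: trimethylaluminium, C[Al](C)C
Why: Methylzirconocene chloride Cp2Zr(Me)Cl, activated by Me3Al, adds methyl and metal across C9≡C10 through a four-centre syn transition state, methyl to internal C9 and metal to terminal C10, and exchange to aluminium leaves the (E)-alkenyl(dimethyl)alane 16; zinc then carries the alkenyl group to the alkenyl divalent palladium iodide formed from 14 and zerovalent palladium, and reductive elimination forms C10–C11 with retention at both alkenes. The closest known reaction type is the Negishi zirconium-catalysed carboalumination of terminal alkynes, silyl-capped buta-1,3-diyne included, followed by zinc- and palladium-mediated alkenyl–alkenyl coupling in the same flask. No ring is closed and no stereocentre is formed; the remote C3 centre is not involved. The step needs methylmetalation of the terminal alkyne only, with methyl at C9 and syn geometry: the unhindered C–H terminus directs the metal to C10, the concerted addition fixes 9E, and C7≡C8 stays inert because it is flanked by tetrasubstituted C6 with the C1 gem-dimethyl and C5 methyl groups. The 11E and 13E geometries come in with 14, and the silyl ethers are poor donors that tolerate the Lewis acidic alane.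

Step 10
Reactants: 17 ring A C20 bis-silyl ether
Product: 18 ring A C20 alcohol [(2E,4E,6E)-9-[(4R)-4-(TBSO)-2,6,6-trimethylcyclohex-1-en-1-yl]-3,7-dimethylnona-2,4,6-trien-8-yn-1-ol]
Conditions: HF·pyridine, pyridine, THF, 0 °C
Reagents that add atoms: none
Why: Selective desilylation: buffered fluoride cleaves the unhindered primary allylic silyl ether much faster than the secondary ring ether, and the medium is too weakly acidic to ionise the allylic polyene.

Step 11
Reactants: 18 ring A C20 alcohol
Product: 19 ring A C20 BT sulfide [2-{[(2E,4E,6E)-9-[(4R)-4-(TBSO)-2,6,6-trimethylcyclohex-1-en-1-yl]-3,7-dimethylnona-2,4,6-trien-8-yn-1-yl]sulfanyl}-1,3-benzothiazole]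
Conditions: 2-mercaptobenzothiazole, PPh3, DIAD, THF, 0 °C
Reagents that add atoms: 2-mercaptobenzothiazole, Sc1nc2ccccc2s1
Why: Mitsunobu thioetherification, an SN2 displacement at the primary allylic carbon that involves no allyl cation, so the 9E, 11E and 13E geometry is kept.

Step 12
Reactants: 19 ring A C20 BT sulfide
Product: 20 ring A C20 BT sulfone [2-{[(2E,4E,6E)-9-[(4R)-4-(TBSO)-2,6,6-trimethylcyclohex-1-en-1-yl]-3,7-dimethylnona-2,4,6-trien-8-yn-1-yl]sulfonyl}-1,3-benzothiazole]
Conditions: (NH4)6Mo7O24·4H2O (10 mol%), 30% H2O2, EtOH, −10 → 0 °C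
Reagents that add atoms: hydrogen peroxide, OO
Why: Molybdenum-catalysed peroxide oxidation of the sulfide through the sulfoxide to the sulfone, in which the electrophilic peroxo complex formed from (NH4)6Mo7O24 and H2O2 attacks sulfur far faster than the conjugated alkenes at low temperature.

Step 13
Reactants: 8 trimethylsilylbutadiyne; 3 (S)-phorenol TBS ether
Product: 22 ring B tertiary alcohol [(4S)-4-(TBSO)-2,6,6-trimethyl-1-[4-(trimethylsilyl)buta-1,3-diyn-1-yl]cyclohex-2-en-1-ol; both C1 epimers], via diynylmagnesium bromide 21 (not isolated)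
Conditions: 8 (1.3 equiv), EtMgBr (1.2 equiv), THF, 0 °C → rt; then 3, 0 → 40 °C; aq. NH4Cl
Reagents that add atoms: none
Why: Alkynyl Grignard 1,2-addition: EtMgBr deprotonates the terminal C–H of 8 (the silyl-capped end is inert to it) and the diynylmagnesium bromide adds to the hindered enone carbonyl, which has no α-hydrogen on either side, so enolisation cannot compete and the hard acetylide does not add in the conjugate sense; the new C6' carbinol centre forms as a mixture of no consequence.

Step 14
Reactants: 22 ring B tertiary alcohol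
Product: 23 ring B enone [(6S)-6-(TBSO)-2,4,4-trimethyl-3-[4-(trimethylsilyl)buta-1,3-diyn-1-yl]cyclohex-2-en-1-one]
Conditions: pyridinium chlorochromate [C5H5NH][CrO3Cl], 4 Å molecular sieves, CH2Cl2, rt
Reagents that add atoms: pyridinium chlorochromate, [O-][Cr](=O)(=O)Cl.c1cc[nH+]cc1
Why: Babler–Dauben oxidative 1,3-transposition: the tertiary chromate ester shifts [3,3] along the C6'–C5'=C4' allyl unit (allyl shifts outrun propargyl shifts in ethynyl vinyl carbinols) and the secondary chromate at C4' is oxidised to the enone conjugated with the diyne, which erases the C6' centre and leaves the enolisable 3'-silyloxy centre alone under these non-basic conditions.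

Step 15
Reactants: 23 ring B enone
Product: 24 ring B cis alcohol [(1R,6S)-6-(TBSO)-2,4,4-trimethyl-3-[4-(trimethylsilyl)buta-1,3-diyn-1-yl]cyclohex-2-en-1-ol]
Conditions: LiBH(s-Bu)3, THF, −78 °C; aq. NH4Cl
Reagents that add atoms: none
Why: 1,2-Reduction of a β,β-disubstituted enone by a bulky trialkylborohydride: the 3'-silyloxy group sits pseudo-equatorial to avoid the axial C1' methyl, the reagent should approach the C4' carbonyl along the less hindered equatorial trajectory, and the resulting pseudo-axial alcohol is cis to O3', so 4'R is set by substrate control from 3'S.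

Step 16
Reactants: 24 ring B cis alcohol
Product: 25 ring B bis-silyl ether [[(1R,6S)-2,4,4-trimethyl-3-[4-(trimethylsilyl)buta-1,3-diyn-1-yl]cyclohex-2-ene-1,6-diyl]bis(oxy)bis(tert-butyldimethylsilane)]
Conditions: TBSOTf, 2,6-lutidine, CH2Cl2, −78 → 0 °C
Reagents that add atoms: tert-butyldimethylsilyl trifluoromethanesulfonate, CC(C)(C)[Si](C)(C)OS(=O)(=O)C(F)(F)F
Why: Silylation of a hindered secondary allylic alcohol with the silyl triflate and a hindered pyridine base, the standard answer where the silyl chloride is too slow; no stereocentre is touched.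

Step 17
Reactants: 25 ring B bis-silyl ether
Product: 26 ring B butadiyne [[(1R,6S)-3-(buta-1,3-diyn-1-yl)-2,4,4-trimethylcyclohex-2-ene-1,6-diyl]bis(oxy)bis(tert-butyldimethylsilane)]
Conditions: K2CO3 (cat.), MeOH/THF, 0 °C; aqueous work-up, pentane extract dried and exchanged into CH2Cl2, used at once
Reagents that add atoms: none
Why: Base-catalysed methanolysis of the alkynyl C–Si bond, as in step 6, with both secondary silyl ethers inert.

Step 18
Reactants: 26 ring B butadiyne; 15 trimethylaluminium; 14 iododiene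
Product: 28 ring B C20 tris-silyl ether [{[(2E,4E,6E)-9-[(3R,4S)-3,4-bis(TBSO)-2,6,6-trimethylcyclohex-1-en-1-yl]-3,7-dimethylnona-2,4,6-trien-8-yn-1-yl]oxy}(tert-butyl)dimethylsilane], via ring B alkenylalane 27 (not isolated)
Conditions: Me3Al (2 equiv), Cp2ZrCl2 (0.5 equiv), CH2Cl2, 0 °C → rt; then 14, ZnCl2 (1 equiv), Pd(PPh3)4 (5 mol%), THF, rt, dark
Reagents that add atoms: trimethylaluminium, C[Al](C)C
Why: The same Negishi methylalumination–cross-coupling as in step 9, with syn delivery of methyl to C9' and aluminium to C10' and coupling to 14 with retention, the silyl ethers (the allylic one at C4' included) being poor donors that should tolerate the alane at room temperature; no stereocentre is formed.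

Step 19
Reactants: 28 ring B C20 tris-silyl ether
Product: 29 ring B C20 alcohol [(2E,4E,6E)-9-[(3R,4S)-3,4-bis(TBSO)-2,6,6-trimethylcyclohex-1-en-1-yl]-3,7-dimethylnona-2,4,6-trien-8-yn-1-ol]
Conditions: HF·pyridine, pyridine, THF, 0 °C
Reagents that add atoms: none
Why: Selective desilylation as in step 10, the primary allylic ether reacting much faster than the two hindered secondary ring ethers.

Step 20
Reactants: 29 ring B C20 alcohol
Product: 30 ring B C20 aldehyde [(2E,4E,6E)-9-[(3R,4S)-3,4-bis(TBSO)-2,6,6-trimethylcyclohex-1-en-1-yl]-3,7-dimethylnona-2,4,6-trien-8-ynal]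
Conditions: MnO2, CH2Cl2, rt, dark
Reagents that add atoms: none
Why: Allylic oxidation with MnO2, which is selective for the primary allylic alcohol, stops at the polyenal and touches neither silyl ethers nor alkene geometry.

Step 21
Reactants: 20 ring A C20 BT sulfone; 30 ring B C20 aldehyde
Product: 32 all-E C40 tris-silyl ether [(3R,3'S,4'R)-3,3',4'-tris(TBSO)-7,8,7',8'-tetradehydro-β,β-carotene], via 15Z isomer 31 (not isolated)
Conditions: NaN(SiMe3)2 added to 20 + 30, THF, −78 °C → rt; aq. NH4Cl; crude product then benzene, 50 °C, dark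
Reagents that add atoms: none
Why: Julia–Kocienski olefination: the sulfone carbanion adds to the aldehyde, Smiles transfer of the benzothiazolyl group and loss of SO2 and benzothiazolone form C15=C15', and any 15Z isomer 31 should relax on gentle warming because the central disubstituted bond of the polyene has the lowest rotation barrier, whereas the trisubstituted 9 and 9' enyne bonds are not touched at this temperature.

Step 22
Reactants: 32 all-E C40 tris-silyl ether
Product: 33 target [(3R,3'S,4'R)-7,8,7',8'-tetradehydro-β,β-carotene-3,3',4'-triol, all-E]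
Conditions: Bu4NF (excess), THF, rt → 40 °C, dark
Reagents that add atoms: none
Why: Fluoride-mediated cleavage of all three silyl ethers under non-acidic conditions, which spares the acid-labile allylic C4' hydroxyl and the polyene; the three stereocentres are not involved.

Compound list
1 | ketoisophorone (2,6,6-trimethylcyclohex-2-ene-1,4-dione) | CC1=CC(=O)CC(C)(C)C1=O | starting material
2 | (S)-phorenol, (4S)-4-hydroxy-2,6,6-trimethylcyclohex-2-en-1-one | CC1=C[C@@H](O)CC(C)(C)C1=O | intermediate
3 | (S)-phorenol TBS ether, (4S)-4-(TBSO)-2,6,6-trimethylcyclohex-2-en-1-one | CC1=C[C@@H](O[Si](C)(C)C(C)(C)C)CC(C)(C)C1=O | intermediate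
4 | lithium (4R)-4-(TBSO)-2,6,6-trimethylcyclohex-1-en-1-olate | CC1=C(O[Li])C(C)(C)C[C@H](O[Si](C)(C)C(C)(C)C)C1 | intermediate
5 | ring A enol triflate, (4R)-4-(TBSO)-2,6,6-trimethylcyclohex-1-en-1-yl trifluoromethanesulfonate | CC1=C(OS(=O)(=O)C(F)(F)F)C(C)(C)C[C@H](O[Si](C)(C)C(C)(C)C)C1 | intermediate
6 | 1,4-bis(trimethylsilyl)buta-1,3-diyne | C[Si](C)(C)C#CC#C[Si](C)(C)C | starting material
7 | lithium 4-(trimethylsilyl)buta-1,3-diyn-1-ide | [Li]C#CC#C[Si](C)(C)C | intermediate
8 | trimethylsilylbutadiyne, buta-1,3-diyn-1-yl(trimethyl)silane | C#CC#C[Si](C)(C)C | intermediate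
9 | ring A silyl-capped diyne, tert-butyldimethyl({(1R)-3,5,5-trimethyl-4-[4-(trimethylsilyl)buta-1,3-diyn-1-yl]cyclohex-3-en-1-yl}oxy)silane | CC1=C(C#CC#C[Si](C)(C)C)C(C)(C)C[C@H](O[Si](C)(C)C(C)(C)C)C1 | intermediate
10 | ring A butadiyne, {[(1R)-4-(buta-1,3-diyn-1-yl)-3,5,5-trimethylcyclohex-3-en-1-yl]oxy}(tert-butyl)dimethylsilane | CC1=C(C#CC#C)C(C)(C)C[C@H](O[Si](C)(C)C(C)(C)C)C1 | intermediate
11 | (E)-3-methylpent-2-en-4-yn-1-ol | C#C/C(C)=C/CO | starting material
12 | tert-butyldimethyl{[(2E)-3-methylpent-2-en-4-yn-1-yl]oxy}silane | C#C/C(C)=C/CO[Si](C)(C)C(C)(C)C | intermediate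
13 | chloro[(1E,3E)-5-(TBSO)-3-methylpenta-1,3-dien-1-yl]zirconocene | Cl[Zr](/C=C/C(C)=C/CO[Si](C)(C)C(C)(C)C)(C1C=CC=C1)C1C=CC=C1 | intermediate
14 | tert-butyl{[(2E,4E)-5-iodo-3-methylpenta-2,4-dien-1-yl]oxy}dimethylsilane | I/C=C/C(C)=C/CO[Si](C)(C)C(C)(C)C | intermediate
15 | trimethylaluminium | C[Al](C)C | starting material
16 | ring A alkenylalane, {(1E)-4-[(4R)-4-(TBSO)-2,6,6-trimethylcyclohex-1-en-1-yl]-2-methylbut-1-en-3-yn-1-yl}dimethylaluminium | CC1=C(C#C/C(C)=C/[Al](C)C)C(C)(C)C[C@H](O[Si](C)(C)C(C)(C)C)C1 | intermediate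
17 | ring A C20 bis-silyl ether, tert-butyl({(2E,4E,6E)-9-[(4R)-4-(TBSO)-2,6,6-trimethylcyclohex-1-en-1-yl]-3,7-dimethylnona-2,4,6-trien-8-yn-1-yl}oxy)dimethylsilane | CC1=C(C#C/C(C)=C/C=C/C(C)=C/CO[Si](C)(C)C(C)(C)C)C(C)(C)C[C@H](O[Si](C)(C)C(C)(C)C)C1 | intermediate
18 | ring A C20 alcohol, (2E,4E,6E)-9-[(4R)-4-(TBSO)-2,6,6-trimethylcyclohex-1-en-1-yl]-3,7-dimethylnona-2,4,6-trien-8-yn-1-ol | CC1=C(C#C/C(C)=C/C=C/C(C)=C/CO)C(C)(C)C[C@H](O[Si](C)(C)C(C)(C)C)C1 | intermediate
19 | ring A C20 BT sulfide | CC1=C(C#C/C(C)=C/C=C/C(C)=C/CSc2nc3ccccc3s2)C(C)(C)C[C@H](O[Si](C)(C)C(C)(C)C)C1 | intermediate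
20 | ring A C20 BT sulfone | CC1=C(C#C/C(C)=C/C=C/C(C)=C/CS(=O)(=O)c2nc3ccccc3s2)C(C)(C)C[C@H](O[Si](C)(C)C(C)(C)C)C1 | intermediate
21 | bromo[4-(trimethylsilyl)buta-1,3-diyn-1-yl]magnesium | Br[Mg]C#CC#C[Si](C)(C)C | intermediate
22 | ring B tertiary alcohol, (4S)-4-(TBSO)-2,6,6-trimethyl-1-[4-(trimethylsilyl)buta-1,3-diyn-1-yl]cyclohex-2-en-1-ol, C1 epimers | CC1=C[C@@H](O[Si](C)(C)C(C)(C)C)CC(C)(C)C1(O)C#CC#C[Si](C)(C)C | intermediate
23 | ring B enone, (6S)-6-(TBSO)-2,4,4-trimethyl-3-[4-(trimethylsilyl)buta-1,3-diyn-1-yl]cyclohex-2-en-1-one | CC1=C(C#CC#C[Si](C)(C)C)C(C)(C)C[C@H](O[Si](C)(C)C(C)(C)C)C1=O | intermediate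
24 | ring B cis alcohol, (1R,6S)-6-(TBSO)-2,4,4-trimethyl-3-[4-(trimethylsilyl)buta-1,3-diyn-1-yl]cyclohex-2-en-1-ol | CC1=C(C#CC#C[Si](C)(C)C)C(C)(C)C[C@H](O[Si](C)(C)C(C)(C)C)[C@@H]1O | intermediate
25 | ring B bis-silyl ether, [(1R,6S)-2,4,4-trimethyl-3-[4-(trimethylsilyl)buta-1,3-diyn-1-yl]cyclohex-2-ene-1,6-diyl]bis(oxy)bis(tert-butyldimethylsilane) | CC1=C(C#CC#C[Si](C)(C)C)C(C)(C)C[C@H](O[Si](C)(C)C(C)(C)C)[C@@H]1O[Si](C)(C)C(C)(C)C | intermediate
26 | ring B butadiyne, [(1R,6S)-3-(buta-1,3-diyn-1-yl)-2,4,4-trimethylcyclohex-2-ene-1,6-diyl]bis(oxy)bis(tert-butyldimethylsilane) | CC1=C(C#CC#C)C(C)(C)C[C@H](O[Si](C)(C)C(C)(C)C)[C@@H]1O[Si](C)(C)C(C)(C)C | intermediate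
27 | ring B alkenylalane, {(1E)-4-[(3R,4S)-3,4-bis(TBSO)-2,6,6-trimethylcyclohex-1-en-1-yl]-2-methylbut-1-en-3-yn-1-yl}dimethylaluminium | CC1=C(C#C/C(C)=C/[Al](C)C)C(C)(C)C[C@H](O[Si](C)(C)C(C)(C)C)[C@@H]1O[Si](C)(C)C(C)(C)C | intermediate
28 | ring B C20 tris-silyl ether, {[(2E,4E,6E)-9-[(3R,4S)-3,4-bis(TBSO)-2,6,6-trimethylcyclohex-1-en-1-yl]-3,7-dimethylnona-2,4,6-trien-8-yn-1-yl]oxy}(tert-butyl)dimethylsilane | CC1=C(C#C/C(C)=C/C=C/C(C)=C/CO[Si](C)(C)C(C)(C)C)C(C)(C)C[C@H](O[Si](C)(C)C(C)(C)C)[C@@H]1O[Si](C)(C)C(C)(C)C | intermediate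
29 | ring B C20 alcohol, (2E,4E,6E)-9-[(3R,4S)-3,4-bis(TBSO)-2,6,6-trimethylcyclohex-1-en-1-yl]-3,7-dimethylnona-2,4,6-trien-8-yn-1-ol | CC1=C(C#C/C(C)=C/C=C/C(C)=C/CO)C(C)(C)C[C@H](O[Si](C)(C)C(C)(C)C)[C@@H]1O[Si](C)(C)C(C)(C)C | intermediate
30 | ring B C20 aldehyde, (2E,4E,6E)-9-[(3R,4S)-3,4-bis(TBSO)-2,6,6-trimethylcyclohex-1-en-1-yl]-3,7-dimethylnona-2,4,6-trien-8-ynal | CC1=C(C#C/C(C)=C/C=C/C(C)=C/C=O)C(C)(C)C[C@H](O[Si](C)(C)C(C)(C)C)[C@@H]1O[Si](C)(C)C(C)(C)C | intermediate
31 | 15Z isomer of the C40 tris-silyl ether | CC1=C(C#C/C(C)=C/C=C/C(C)=C/C=C\C=C(C)\C=C\C=C(/C)C#CC2=C(C)[C@@H](O[Si](C)(C)C(C)(C)C)[C@@H](O[Si](C)(C)C(C)(C)C)CC2(C)C)C(C)(C)C[C@H](O[Si](C)(C)C(C)(C)C)C1 | intermediate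
32 | all-E C40 tris-silyl ether, (3R,3'S,4'R)-3,3',4'-tris(TBSO)-7,8,7',8'-tetradehydro-β,β-carotene | CC1=C(C#C/C(C)=C/C=C/C(C)=C/C=C/C=C(C)/C=C/C=C(\C)C#CC2=C(C)[C@@H](O[Si](C)(C)C(C)(C)C)[C@@H](O[Si](C)(C)C(C)(C)C)CC2(C)C)C(C)(C)C[C@H](O[Si](C)(C)C(C)(C)C)C1 | intermediate
33 | CNP0323983.1, (3R,3'S,4'R)-7,8,7',8'-tetradehydro-β,β-carotene-3,3',4'-triol, all-E | CC1=C(C#C/C(C)=C/C=C/C(C)=C/C=C/C=C(C)/C=C/C=C(\C)C#CC2=C(C)[C@@H](O)[C@@H](O)CC2(C)C)C(C)(C)C[C@H](O)C1 | target

Total step count: 22.
Longest linear sequence: 12 steps (steps 1, 2, 13 to 22); the ring A branch is 11 steps (1 to 3, 5, 6, 9 to 12, 21, 22).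

Three steps most likely to fail

1. Step 9 (the same operation recurs in step 18). The terminal diyne may oligomerise or be metalated at C10 instead of carbometalated, methyl delivery may lose regiocontrol, or transfer from aluminium through zinc to palladium may lag so that the alkenyl metal is simply protonated. Fallback for ring A, setting out from 5 and 11 and coming back at 18: Sonogashira coupling of 5 with 11 (PdCl2(PPh3)2, CuI, i-Pr2NH, DMF, rt) should give the C15 enynol F1, whose 9E geometry is taken over from 11. MnO2 in CH2Cl2 then gives the C15 enynal F2. Horner–Wadsworth–Emmons olefination with triethyl 3-methyl-4-phosphonobut-2-enoate (LiN(SiMe3)2, THF, −78 → 0 °C) gives the C20 ethyl ester F3, any 13Z isomer being removed by chromatography. Reduction with i-Bu2AlH (CH2Cl2, −78 °C) returns to 18.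

2. Step 14. The chromate ester may shift towards the alkyne instead of the alkene, the shift may be slow next to the bulky silyloxy group, or the acidic oxidant may degrade the diyne. Fallback, setting out from 22 and coming back at 23: the rearrangement is separated from the oxidation. Catalytic p-TsOH in wet THF at rt (the anionotropic allylic rearrangement typical of ethynyl vinyl carbinols) should move the hydroxyl to C4' and give the secondary allylic alcohol F4 as a mixture of C4' epimers, and MnO2 in CH2Cl2 oxidises this to 23.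

3. Step 15. Hydride delivery may show poor facial selectivity and give much trans alcohol, or hydride may add in the conjugate sense along the enediyne. Fallback, setting out from 23 and coming back at 26: reduction under Luche conditions (NaBH4, CeCl3·7H2O, MeOH, −78 °C), where axial attack should favour the trans alcohol F5. Mitsunobu inversion with 4-nitrobenzoic acid (PPh3, DIAD, toluene, 0 °C → rt) gives the cis 4-nitrobenzoate F6. K2CO3 in MeOH removes the ester and the alkynyl silyl group in one operation to give the desilylated cis alcohol F7, and TBSOTf with 2,6-lutidine then gives 26, so that steps 16 and 17 are replaced.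

Further compounds
F1 | step 9 | (2E)-5-[(4R)-4-(TBSO)-2,6,6-trimethylcyclohex-1-en-1-yl]-3-methylpent-2-en-4-yn-1-ol | CC1=C(C#C/C(C)=C/CO)C(C)(C)C[C@H](O[Si](C)(C)C(C)(C)C)C1
F2 | step 9 | (2E)-5-[(4R)-4-(TBSO)-2,6,6-trimethylcyclohex-1-en-1-yl]-3-methylpent-2-en-4-ynal | CC1=C(C#C/C(C)=C/C=O)C(C)(C)C[C@H](O[Si](C)(C)C(C)(C)C)C1
F3 | step 9 | ethyl (2E,4E,6E)-9-[(4R)-4-(TBSO)-2,6,6-trimethylcyclohex-1-en-1-yl]-3,7-dimethylnona-2,4,6-trien-8-ynoate | CC1=C(C#C/C(C)=C/C=C/C(C)=C/C(=O)OCC)C(C)(C)C[C@H](O[Si](C)(C)C(C)(C)C)C1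
F4 | step 14 | (6S)-6-(TBSO)-2,4,4-trimethyl-3-[4-(trimethylsilyl)buta-1,3-diyn-1-yl]cyclohex-2-en-1-ol, C1 epimer mixture | CC1=C(C#CC#C[Si](C)(C)C)C(C)(C)C[C@H](O[Si](C)(C)C(C)(C)C)C1O
F5 | step 15 | (1S,6S)-6-(TBSO)-2,4,4-trimethyl-3-[4-(trimethylsilyl)buta-1,3-diyn-1-yl]cyclohex-2-en-1-ol (trans) | CC1=C(C#CC#C[Si](C)(C)C)C(C)(C)C[C@H](O[Si](C)(C)C(C)(C)C)[C@H]1O
F6 | step 15 | (1R,6S)-6-(TBSO)-2,4,4-trimethyl-3-[4-(trimethylsilyl)buta-1,3-diyn-1-yl]cyclohex-2-en-1-yl 4-nitrobenzoate (cis) | CC1=C(C#CC#C[Si](C)(C)C)C(C)(C)C[C@H](O[Si](C)(C)C(C)(C)C)[C@@H]1OC(=O)c2ccc(cc2)[N+](=O)[O-]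
F7 | step 15 | (1R,6S)-3-(buta-1,3-diyn-1-yl)-6-(TBSO)-2,4,4-trimethylcyclohex-2-en-1-ol (cis) | CC1=C(C#CC#C)C(C)(C)C[C@H](O[Si](C)(C)C(C)(C)C)[C@@H]1O
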